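(The earlier runs and the new flask are simulated with constants of no real substance; noise was put on by code.)

The meeting opened on the row of flasks and on what Sunday's and Monday's runs could say about it.

the same everywhere: Tsp 14 mM (held)
- Sunday's: Sbt 0.11 M; run made earlier
- Monday's: Sbt 2.4 M; run made earlier
- alder: Sbt 0.20 M; time 2.5 min
- elm: Sbt 0.40 M; time 2.5 min
- cedar: Sbt 0.80 M; time 2.5 min
- larch: Sbt 1.5 M; time 2.5 min
- oak: Sbt 3.0 M; time 2.5 min

| run | time / min | Prd / % | Sbt / % |
|---|---|---|---|
| Sunday's | 0.200 | 1.4 | 97.2 |
| Sunday's | 0.333 | 4.9 | 95.6 |
| Sunday's | 0.500 | 8.9 | 93.6 |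
| Sunday's | 0.833 | 14.1 | 89.9 |
| Sunday's | 1.50 | 22.9 | 78.6 |
| Sunday's | 2.50 | 36.2 | 64.0 |
| Monday's | 0.417 | 2.0 | 96.6 |
| Monday's | 0.833 | 4.7 | 94.5 |
| Monday's | 1.33 | 9.4 | 92.4 |
| Monday's | 1.50 | 11.8 | 91.2 |
| Monday's | 2.00 | 11.5 | 88.1 |
| Monday's | 2.50 | 16.1 | 83.3 |

(readings scatter by 1 percentage point)

- at the start none of Tsp is in solution
- a reading or a percentage of Prd counts all its forms, free or not
- the concentration of Prd that is asked is that of its free form alone
- "hardly changes" means that all values lie within two and a half points (for a concentration: within two and a half percent of the largest)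

1. [Prd] (only what is free in solution) at the end for alder, elm, cedar, larch, oak, in this order
2. the course of these numbers from the first flask to the last (rises all the way / falls, then rises / rises, then falls / hardly changes / falls all the way)

The chair reported that Sunday's run lost Sbt at a fractional pace of 0.179 min⁻¹, which looked pseudo-first-order, while Monday's run, with its far larger charge, lost it at 0.0731 min⁻¹, a slower pace.

A colleague answered that Monday's run had still consumed ten times as much Sbt per litre, so the rate grows with the charge and levels off. She proposed rate = a·c(Sbt)/(1 + c(Sbt)/K), where K is the charge at which the two terms below the line are equal.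

She then separated the variables and integrated in closed form. The logarithm of charged over remaining c(Sbt), plus the c(Sbt) consumed divided by K, equals a times the time. Both runs ended at the same time under the same gas, so the sum had to match between them, and that gave K = 1.37 M. The sum itself came to 0.475, which she named the gas clock. Both are reckoned from the end readings of the two runs, so they are uncertain through the scatter of 1 percentage point in those readings.

The row shares that gas and that time, so she carried the clock over to it. For oak the conversion is small, so the logarithm is close to the converted fraction, and the fraction is the clock divided by 1 + c(Sbt)/K, or 14.9 %. That makes 0.447 M of Prd. She stressed that this is a total of all forms, as the readings are, and not the free concentration asked.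

The forecast, made from the same runs, gave 0.069 M, 0.127 M, 0.216 M, 0.32 M and 0.44 M as free Prd, a course that rises all the way, on the ground that “The runs cannot reveal any binding”.

The flasks gave free Prd of 0.0684 M, 0.125 M, 0.176 M, 0.179 M and 0.182 M, a course that rises all the way.

    Tsp ⇌ Tsp2, rate k1*(csat - [Tsp2]) (kL = 0.290 s⁻¹)
    Tsp3 ⇌ Prd, rate k2*(cs2 - [Prd]) while solid is left; crystals form when [Prd] > cs2 (solubility = 0.170 M, k = 0.220 s⁻¹)
    Sbt + Tsp2 → Prd (k = 0.230 M⁻¹ s⁻¹)
    Sbt → Sid (k = 6.80 × 10⁻⁶ s⁻¹)

In oak, the 86.0 % of Sbt left at the end puts the clock sum at 0.456 against 0.475, and Prd of all forms stands at 0.416 M. Free Prd is 0.182 M, and taking away the solubility limit of 0.17 M lifts it to 0.416 M, since 7.79 % of oak's charge stands as crystals of Tsp3. In larch, with 79.3 % of its Sbt left, the sum reads 0.460, 8.73 % of the charge is Tsp3, and free Prd is 0.179 M.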